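**Retrosynthetic overview**

- The strategy rests on the acyloin embedded in ring C: C3 (bearing OH, ring B and the C2 methylene) is bonded directly to the C4 ketone conjugated with ring A. The C3–C4 bond is cut as a retro-benzoin.
- This leads to an O-phenacyl salicylaldehyde in which the formyl carbon becomes C4 and the ketone carbon becomes C3. Ring C is the only ring made in the route; it is closed last, and the single stereocentre is set in the same step. The two methoxymethyl ethers are then removed.
- The O1–C2 ether comes from Williamson alkylation of 2-hydroxy-4,6-bis(methoxymethoxy)benzaldehyde (from 2,4,6-trihydroxybenzaldehyde) with the ring-B phenacyl bromide.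
- The ring-B piece comes from 2',4'-dimethoxyacetophenone: dioxolane masking, metalation between the two methoxy groups, prenylation, unmasking, and α-bromination through the silyl enol ether. This avoids any electrophilic acylation or halogenation of a prenylated arene.

Key step: step 6

Assumption: the (5aR,10bS) enantiomer of the aminoindanol-derived triazolium salt is taken to give the (R) carbinol; if a trial run shows the opposite sense, the (5aS,10bR) salt (also commercial) is used with no other change.

**Route**

Step 1
Reactants: 1 1-(2,4-dimethoxyphenyl)ethan-1-one (2',4'-dimethoxyacetophenone)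
Product: 2 2-(2,4-dimethoxyphenyl)-2-methyl-1,3-dioxolane
Conditions: ethylene glycol (5 equiv), HC(OEt)3 (2 equiv), p-TsOH·H2O (cat.), 40 °C; Et3N quench
Reagents that add atoms: ethylene glycol, OCCO
Why: Acid-catalysed ketalisation driven by the orthoformate as water scavenger masks the ketone against n-BuLi and leaves the ring position between the two methoxy groups as the most acidic site.

Step 2
Reactants: 2 2-(2,4-dimethoxyphenyl)-2-methyl-1,3-dioxolane; 3 1-bromo-3-methylbut-2-ene (prenyl bromide)
Product: 6 1-[2,4-dimethoxy-3-(3-methylbut-2-en-1-yl)phenyl]ethan-1-one, via aryllithium 4 (not isolated), via prenylated dioxolane 5 (not isolated)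
Conditions: n-BuLi (1.2 equiv), THF, 0 °C to rt; 3 (1.3 equiv), −78 °C to rt; then 2 M HCl (aq), rt
Reagents that add atoms: water, O
Why: Directed ortho-metalation should occur at the carbon flanked by both methoxy groups, the aryllithium is alkylated at the primary carbon of the allylic bromide, and dilute aqueous acid at room temperature cleaves the electron-rich aryl ketal without touching the trisubstituted alkene.

Step 3
Reactants: 6 1-[2,4-dimethoxy-3-(3-methylbut-2-en-1-yl)phenyl]ethan-1-one
Product: 8 2-bromo-1-[2,4-dimethoxy-3-(3-methylbut-2-en-1-yl)phenyl]ethan-1-one, via silyl enol ether 7 (not isolated)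
Conditions: Me3SiOTf (1.2 equiv), Et3N (1.3 equiv), CH2Cl2, 0 °C; then NBS (1.05 equiv), THF, −78 to 0 °C
Reagents that add atoms: Me3SiOTf, C[Si](C)(C)OS(=O)(=O)C(F)(F)F (silyl group of intermediate 7 only); NBS, O=C1CCC(=O)N1Br
Why: α-Bromination of a ketone through its silyl enol ether: only the methyl side can enolise, and the enol ether should react with one equivalent of NBS at low temperature far faster than the prenyl double bond or the arene.

Step 4
Reactants: 9 2,4,6-trihydroxybenzaldehyde
Product: 10 2-hydroxy-4,6-bis(methoxymethoxy)benzaldehyde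
Conditions: MOMCl (2.2 equiv), i-Pr2NEt (2.5 equiv), CH2Cl2, 0 °C to rt
Reagents that add atoms: chloromethyl methyl ether (MOMCl), COCCl
Why: O-Alkylation with the chloromethyl ether takes the 4-OH and one ortho-OH (the two ortho positions are equivalent by symmetry), and the remaining ortho-OH, hydrogen-bonded to the formyl oxygen, is the least nucleophilic, so the reaction should stop at the bis-ether.

Step 5
Reactants: 10 2-hydroxy-4,6-bis(methoxymethoxy)benzaldehyde; 8 2-bromo-1-[2,4-dimethoxy-3-(3-methylbut-2-en-1-yl)phenyl]ethan-1-one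
Product: 11 2-{2-[2,4-dimethoxy-3-(3-methylbut-2-en-1-yl)phenyl]-2-oxoethoxy}-4,6-bis(methoxymethoxy)benzaldehyde
Conditions: K2CO3 (1.5 equiv), acetone, rt
Reagents that add atoms: none
Why: Williamson ether synthesis with a highly reactive phenacyl bromide; carbonate at room temperature is chosen so that the product does not go on to the intramolecular aldol condensation (Rap–Stoermer pathway) seen on heating.

Step 6
Reactants: 11 2-{2-[2,4-dimethoxy-3-(3-methylbut-2-en-1-yl)phenyl]-2-oxoethoxy}-4,6-bis(methoxymethoxy)benzaldehyde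
Product: 12 (3R)-3-[2,4-dimethoxy-3-(3-methylbut-2-en-1-yl)phenyl]-3-hydroxy-5,7-bis(methoxymethoxy)-2,3-dihydro-4H-chromen-4-one
Conditions: (5aR,10bS)-2-(pentafluorophenyl)-5a,10b-dihydro-4H,6H-indeno[2,1-b][1,2,4]triazolo[4,3-d][1,4]oxazin-2-ium tetrafluoroborate (C18H11BF9N3O, 20 mol%), Et3N (20 mol%), toluene, rt, Ar
Reagents that add atoms: none
Why: The triazolylidene freed by Et3N adds to the formyl group, proton transfer gives the enaminol acyl-anion equivalent, its nucleophilic carbon (future C4) attacks the tethered aryl ketone (future C3), and collapse of the adduct releases the carbene and the α-hydroxy ketone. The closest known reaction type is the carbene-catalysed intramolecular crossed aldehyde–ketone benzoin of O-phenacyl salicylaldehydes to 3-aryl-3-hydroxychroman-4-ones. Ring C closes in a 6-exo-trig mode with formation of C3–C4. The C3 configuration is set by the chiral carbene: its fused indane shields one side of the enaminol, and the hydrogen bond from the enaminol OH to the ketone oxygen fixes which ketone face is presented. The step needs the aldehyde as sole acyl donor and the ketone as acceptor; this is secured because only the formyl carbon carries the hydrogen needed for enaminol formation, while intermolecular aldehyde–aldehyde coupling is disfavoured by the two ortho alkoxy groups and by the tether. The weak amine base in catalytic amount should keep the acidic OCH2C(=O) methylene out of the competing aldol condensation, and the product has no hydrogen on C3 and cannot epimerise.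

Step 7
Reactants: 12 (3R)-3-[2,4-dimethoxy-3-(3-methylbut-2-en-1-yl)phenyl]-3-hydroxy-5,7-bis(methoxymethoxy)-2,3-dihydro-4H-chromen-4-one
Product: 13 (3R)-3-[2,4-dimethoxy-3-(3-methylbut-2-en-1-yl)phenyl]-3,5,7-trihydroxy-2,3-dihydro-4H-chromen-4-one (CNP0269650.1)
Conditions: 3 M HCl (aq), MeOH, 40 °C
Reagents that add atoms: none
Why: Acid-catalysed acetal cleavage (methanolysis) of the two aryl methoxymethyl ethers; ionisation at C3 is disfavoured by the adjacent carbonyl, C3 is quaternary and cannot epimerise, and the prenyl group has no free ortho hydroxyl to cyclise onto.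

**Compound list**

1 | 1-(2,4-dimethoxyphenyl)ethan-1-one | CC(=O)c1ccc(OC)cc1OC | starting material
2 | 2-(2,4-dimethoxyphenyl)-2-methyl-1,3-dioxolane | CC1(OCCO1)c1ccc(OC)cc1OC | intermediate
3 | 1-bromo-3-methylbut-2-ene (prenyl bromide) | CC(C)=CCBr | starting material
4 | [2,6-dimethoxy-3-(2-methyl-1,3-dioxolan-2-yl)phenyl]lithium | [Li]c1c(OC)ccc(C2(C)OCCO2)c1OC | intermediate
5 | 2-[2,4-dimethoxy-3-(3-methylbut-2-en-1-yl)phenyl]-2-methyl-1,3-dioxolane | CC1(OCCO1)c1ccc(OC)c(CC=C(C)C)c1OC | intermediate
6 | 1-[2,4-dimethoxy-3-(3-methylbut-2-en-1-yl)phenyl]ethan-1-one | CC(=O)c1ccc(OC)c(CC=C(C)C)c1OC | intermediate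
7 | ({1-[2,4-dimethoxy-3-(3-methylbut-2-en-1-yl)phenyl]ethenyl}oxy)trimethylsilane | C=C(O[Si](C)(C)C)c1ccc(OC)c(CC=C(C)C)c1OC | intermediate
8 | 2-bromo-1-[2,4-dimethoxy-3-(3-methylbut-2-en-1-yl)phenyl]ethan-1-one | BrCC(=O)c1ccc(OC)c(CC=C(C)C)c1OC | intermediate
9 | 2,4,6-trihydroxybenzaldehyde | O=Cc1c(O)cc(O)cc1O | starting material
10 | 2-hydroxy-4,6-bis(methoxymethoxy)benzaldehyde | O=Cc1c(O)cc(OCOC)cc1OCOC | intermediate
11 | 2-{2-[2,4-dimethoxy-3-(3-methylbut-2-en-1-yl)phenyl]-2-oxoethoxy}-4,6-bis(methoxymethoxy)benzaldehyde | O=Cc1c(OCOC)cc(OCOC)cc1OCC(=O)c1ccc(OC)c(CC=C(C)C)c1OC | intermediate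
12 | (3R)-3-[2,4-dimethoxy-3-(3-methylbut-2-en-1-yl)phenyl]-3-hydroxy-5,7-bis(methoxymethoxy)-2,3-dihydro-4H-chromen-4-one | COc1ccc([C@@]2(O)COc3cc(OCOC)cc(OCOC)c3C2=O)c(OC)c1CC=C(C)C | intermediate
13 | (3R)-3-[2,4-dimethoxy-3-(3-methylbut-2-en-1-yl)phenyl]-3,5,7-trihydroxy-2,3-dihydro-4H-chromen-4-one | COc1ccc([C@@]2(O)COc3cc(O)cc(O)c3C2=O)c(OC)c1CC=C(C)C | target

**Summary**

Total step count: 7. Longest linear sequence: 6 steps (steps 1, 2, 3, 5, 6 and 7, from compound 1).

Steps most likely to fail:

1. Step 6. The bulky chiral carbene may add only slowly to the formyl group flanked by two alkoxy substituents, so that turnover stalls and base-mediated aldol condensation of the OCH2C(=O) methylene onto the aldehyde takes over; face discrimination at the ortho-substituted aryl ketone may also be weak. The fallback sets out from 11 and comes back at 12. Ring C is closed without asymmetric induction using the compact achiral carbene from 2-(pentafluorophenyl)-6,7-dihydro-5H-pyrrolo[2,1-c][1,2,4]triazol-2-ium tetrafluoroborate and Et3N, giving the racemic hydroxy ketone F1. The stereocentre is then erased and rebuilt under reagent control: dehydration with SOCl2 in pyridine at 0 °C gives the isoflavone F2; conjugate reduction with LiBH(s-Bu)3 in THF at −78 °C gives the racemic isoflavanone F3; its sodium enolate (NaN(SiMe3)2, THF, −78 °C) is oxidised with the enantiomer of [(8,8-dichlorocamphoryl)sulfonyl]oxaziridine that delivers the (R) carbinol, which is 12.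

2. Step 7. Under the protic acid needed for acetal cleavage, HCl or methanol may add across the prenyl double bond, or the tertiary benzylic hydroxyl may be lost with formation of the isoflavone. The fallback sets out from 9 (and uses 8) and comes back at 13; it carries the two ring-A phenols as allyl ethers, which are removed under neutral conditions. Compound 9 is alkylated with allyl bromide (2.1 equiv) and K2CO3 in DMF at rt to give 2-hydroxy-4,6-bis(prop-2-en-1-yloxy)benzaldehyde F4, the hydrogen-bonded ortho hydroxyl reacting last. Alkylation of F4 with 8 (K2CO3, acetone, rt) gives the bis-allyl keto-aldehyde F5, and the carbene cyclisation of step 6 gives the bis-allyl hydroxy ketone F6. Pd(PPh3)4 (zerovalent palladium, 5 mol%) with morpholine in THF at rt then transfers both allyl groups to the amine and gives 13.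

3. Step 2. Metalation may occur beside the dioxolane instead of between the methoxy groups, or the aryllithium may attack the tertiary end of the allylic bromide and give the transposed (1,1-dimethylallyl) isomer. The fallback sets out from 3 and comes back at 6; it introduces the prenyl group first on a symmetric arene where the site of metalation is unambiguous. Commercial 1,3-dimethoxybenzene F7 is lithiated (n-BuLi, THF, 0 °C to rt) and alkylated with 3 to give 1,3-dimethoxy-2-(3-methylbut-2-en-1-yl)benzene F8. Vilsmeier–Haack formylation (POCl3, DMF, 0 to 60 °C; aqueous NaOAc) para to one methoxy group gives 2,4-dimethoxy-3-(3-methylbut-2-en-1-yl)benzaldehyde F9. Addition of MeMgBr (THF, 0 °C) gives the racemic carbinol F10, and oxidation with MnO2 in CH2Cl2 at rt gives 6.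

**Further compounds**

F1 | step 6 | racemic 3-[2,4-dimethoxy-3-(3-methylbut-2-en-1-yl)phenyl]-3-hydroxy-5,7-bis(methoxymethoxy)-2,3-dihydro-4H-chromen-4-one | COc1ccc(C2(O)COc3cc(OCOC)cc(OCOC)c3C2=O)c(OC)c1CC=C(C)C
F2 | step 6 | 3-[2,4-dimethoxy-3-(3-methylbut-2-en-1-yl)phenyl]-5,7-bis(methoxymethoxy)-4H-chromen-4-one | COc1ccc(C2=COc3cc(OCOC)cc(OCOC)c3C2=O)c(OC)c1CC=C(C)C
F3 | step 6 | racemic 3-[2,4-dimethoxy-3-(3-methylbut-2-en-1-yl)phenyl]-5,7-bis(methoxymethoxy)-2,3-dihydro-4H-chromen-4-one | COc1ccc(C2COc3cc(OCOC)cc(OCOC)c3C2=O)c(OC)c1CC=C(C)C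
F4 | step 7 | 2-hydroxy-4,6-bis(prop-2-en-1-yloxy)benzaldehyde | O=Cc1c(O)cc(OCC=C)cc1OCC=C
F5 | step 7 | 2-{2-[2,4-dimethoxy-3-(3-methylbut-2-en-1-yl)phenyl]-2-oxoethoxy}-4,6-bis(prop-2-en-1-yloxy)benzaldehyde | O=Cc1c(OCC=C)cc(OCC=C)cc1OCC(=O)c1ccc(OC)c(CC=C(C)C)c1OC
F6 | step 7 | (3R)-3-[2,4-dimethoxy-3-(3-methylbut-2-en-1-yl)phenyl]-3-hydroxy-5,7-bis(prop-2-en-1-yloxy)-2,3-dihydro-4H-chromen-4-one | COc1ccc([C@@]2(O)COc3cc(OCC=C)cc(OCC=C)c3C2=O)c(OC)c1CC=C(C)C
F7 | step 2 | 1,3-dimethoxybenzene (commercial input of the fallback) | COc1cccc(OC)c1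
F8 | step 2 | 1,3-dimethoxy-2-(3-methylbut-2-en-1-yl)benzene | COc1cccc(OC)c1CC=C(C)C
F9 | step 2 | 2,4-dimethoxy-3-(3-methylbut-2-en-1-yl)benzaldehyde | O=Cc1ccc(OC)c(CC=C(C)C)c1OC
F10 | step 2 | racemic 1-[2,4-dimethoxy-3-(3-methylbut-2-en-1-yl)phenyl]ethan-1-ol | CC(O)c1ccc(OC)c(CC=C(C)C)c1OC
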